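**Retrosynthetic overview**

1. Rings: A (methoxy ring), B (central ring) and C (chlorophenol ring) form the phenanthrene, numbered C2 (Cl), C3 (OH), C4 (ring D), C6 (ring E), C7 (OMe); ring D is the phenol ring with the CH2CH2 bridge para to its OH; ring E is the second chlorophenol ring.
2. Last C–C bond and last ring: the bridge CH2 is joined to the ring E carbon lying between C–Cl and the biaryl carbon by hydroboration of a ring D styrene and intramolecular B-alkyl Suzuki–Miyaura coupling with the only C–Br bond of the precursor; one operation closes the 12-membered ring and locks both biaryl axes, and acid then removes three MOM groups.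
3. Enabling feature: rings D and E stand on C4 (bay) and C6 of the rigid phenanthrene, whose two exocyclic bonds run parallel, so rings A–C act as a U-shaped template that places the ring D carbon para to its oxygen (bearing the two-carbon arm) within reach of the ring E carbon between C–Cl and the biaryl bond.
4. The open precursor is cut at its two biaryl bonds: C6–ring E (Suzuki–Miyaura with an iodide from directed ortho-metalation of MOM-protected 3-bromo-4-chlorophenol) and C4–ring D (Suzuki–Miyaura at a bay bromide placed by the C3 phenol).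
5. Phenanthrene from 6-bromovanillin and 2-bromo-5-chloro-4-hydroxybenzaldehyde: Suzuki–Miyaura biaryl coupling, then hydrazine closure of ring B from the 2,2'-dialdehyde; ring order B, then the macrocycle.

Key step: step 16

Remark: the target SMILES carries no stereodescriptor, so the helically twisted macrocycle is prepared as the racemate.

**Route**

Step 1
Reactants: 1 2-bromo-4-hydroxybenzaldehyde
Product: 2 2-bromo-5-chloro-4-hydroxybenzaldehyde
Conditions: SO2Cl2 (1.05 equiv), AcOH, 40 °C
Reagents that add atoms: sulfuryl chloride, O=S(=O)(Cl)Cl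
Why: Electrophilic aromatic chlorination ortho to the phenol; the para position carries the formyl group and, of the two ortho carbons, C5 is open while C3 is shielded by the neighbouring bromine.

Step 2
Reactants: 3 2-bromo-4-hydroxy-5-methoxybenzaldehyde (6-bromovanillin)
Product: 4 5-bromo-4-formyl-2-methoxyphenyl 4-methylbenzenesulfonate
Conditions: TsCl, K2CO3, acetone, reflux
Reagents that add atoms: 4-toluenesulfonyl chloride, Cc1ccc(cc1)S(=O)(=O)Cl
Why: O-sulfonylation of the phenol; the tosylate masks the oxygen that later becomes the triflate, deactivates ring A toward the later bromination and is inert to the palladium catalysts used before its removal.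

Step 3
Reactants: 4 5-bromo-4-formyl-2-methoxyphenyl 4-methylbenzenesulfonate, 2 2-bromo-5-chloro-4-hydroxybenzaldehyde
Product: 6 4'-chloro-2,2'-diformyl-5'-hydroxy-4-methoxybiphenyl-5-yl 4-methylbenzenesulfonate, via aryl pinacol boronate 5 (not isolated)
Conditions: B2pin2, PdCl2(dppf) (5 mol%), KOAc, 1,4-dioxane, 90 °C; then 2, K3PO4 (aq), 90 °C
Reagents that add atoms: none
Why: Miyaura borylation of the aryl bromide followed in the same flask by Suzuki–Miyaura coupling at the C–Br bond of 2, which reacts ahead of its C–Cl bond and of the aryl tosylate, so that both formyl groups end up ortho to the new biaryl bond.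

Step 4
Reactants: 6 4'-chloro-2,2'-diformyl-5'-hydroxy-4-methoxybiphenyl-5-yl 4-methylbenzenesulfonate
Product: 7 2-chloro-3-hydroxy-7-methoxyphenanthren-6-yl 4-methylbenzenesulfonate
Conditions: N2H4·H2O (1.5 equiv), AcOH, reflux
Reagents that add atoms: none
Why: Double condensation of the 2,2'-dialdehyde with hydrazine gives the cyclic azine, which extrudes N2 in hot acetic acid to form the C9=C10 bond (hydrazine-mediated reductive carbonyl coupling, the nitrogen counterpart of a McMurry ring closure), so the substitution pattern of the phenanthrene is fixed by the preceding cross-coupling and not by a regioselective cyclization.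

Step 5
Reactants: 7 2-chloro-3-hydroxy-7-methoxyphenanthren-6-yl 4-methylbenzenesulfonate
Product: 8 4-bromo-2-chloro-3-hydroxy-7-methoxyphenanthren-6-yl 4-methylbenzenesulfonate
Conditions: NBS (1.0 equiv), iPr2NH (10 mol%), CH2Cl2, 0 °C
Reagents that add atoms: N-bromosuccinimide, O=C1CCC(=O)N1Br
Why: Electrophilic aromatic bromination of a phenol: the free C3 hydroxyl activates only C4, because C2 carries chlorine and the para position is a ring fusion, while the tosylate keeps ring A unreactive (the same site selectivity as C1 halogenation of 2-naphthols).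

Step 6
Reactants: 8 4-bromo-2-chloro-3-hydroxy-7-methoxyphenanthren-6-yl 4-methylbenzenesulfonate
Product: 9 4-bromo-2-chloro-7-methoxy-3-(methoxymethoxy)phenanthren-6-yl 4-methylbenzenesulfonate
Conditions: NaH, MOMCl, DMF, 0 °C to rt
Reagents that add atoms: chloromethyl methyl ether, COCCl
Why: Williamson-type O-alkylation of the hindered phenoxide with a small, highly reactive chloromethyl ether.

Step 7
Reactants: 10 3-bromo-4-hydroxybenzaldehyde
Product: 11 3-bromo-4-(methoxymethoxy)benzaldehyde
Conditions: MOMCl, K2CO3, DMF, 0 °C to rt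
Reagents that add atoms: chloromethyl methyl ether, COCCl
Why: O-alkylation of an acidic phenol to the MOM acetal, which survives all later basic and palladium-mediated steps.

Step 8
Reactants: 11 3-bromo-4-(methoxymethoxy)benzaldehyde
Product: 12 2-bromo-4-ethenyl-1-(methoxymethoxy)benzene
Conditions: Ph3PCH3Br, KOtBu, THF, 0 °C to rt
Reagents that add atoms: methyltriphenylphosphonium bromide, C[P+](c1ccccc1)(c1ccccc1)c1ccccc1.[Br-]
Why: Wittig methylenation of the aldehyde installs the vinyl group whose terminal carbon becomes the bridge CH2 bonded to ring E.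

Step 9
Reactants: 12 2-bromo-4-ethenyl-1-(methoxymethoxy)benzene
Product: 13 2-[5-ethenyl-2-(methoxymethoxy)phenyl]-4,4,5,5-tetramethyl-1,3,2-dioxaborolane
Conditions: B2pin2, PdCl2(dppf) (3 mol%), KOAc, 1,4-dioxane, 85 °C
Reagents that add atoms: bis(pinacolato)diboron, CC1(C)OB(OC1(C)C)B1OC(C)(C)C(C)(C)O1
Why: Miyaura borylation of the aryl bromide; acetate as base does not promote Heck or Suzuki side reactions of the styrene.

Step 10
Reactants: 9 4-bromo-2-chloro-7-methoxy-3-(methoxymethoxy)phenanthren-6-yl 4-methylbenzenesulfonate, 13 2-[5-ethenyl-2-(methoxymethoxy)phenyl]-4,4,5,5-tetramethyl-1,3,2-dioxaborolane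
Product: 14 2-chloro-4-[5-ethenyl-2-(methoxymethoxy)phenyl]-7-methoxy-3-(methoxymethoxy)phenanthren-6-yl 4-methylbenzenesulfonate
Conditions: Pd(OAc)2 (5 mol%), SPhos (10 mol%), K3PO4, toluene/H2O, 90 °C
Reagents that add atoms: none
Why: Suzuki–Miyaura coupling of a hindered aryl bromide with a dialkylbiarylphosphine ligand made for tri- and tetra-ortho-substituted biaryls; oxidative addition at the bay C–Br bond should be much faster than at the C2–Cl bond or the tosylate.

Step 11
Reactants: 14 2-chloro-4-[5-ethenyl-2-(methoxymethoxy)phenyl]-7-methoxy-3-(methoxymethoxy)phenanthren-6-yl 4-methylbenzenesulfonate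
Product: 15 2-chloro-4-[5-ethenyl-2-(methoxymethoxy)phenyl]-7-methoxy-3-(methoxymethoxy)phenanthren-6-ol
Conditions: KOH, MeOH/THF/H2O, 60 °C; then aqueous NH4Cl
Reagents that add atoms: none
Why: Saponification of the aryl sulfonate by attack of hydroxide at sulfur frees the C6 phenol; MOM acetals, the aryl chloride and the styrene are stable to base.

Step 12
Reactants: 15 2-chloro-4-[5-ethenyl-2-(methoxymethoxy)phenyl]-7-methoxy-3-(methoxymethoxy)phenanthren-6-ol
Product: 16 2-chloro-4-[5-ethenyl-2-(methoxymethoxy)phenyl]-7-methoxy-3-(methoxymethoxy)phenanthren-6-yl trifluoromethanesulfonate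
Conditions: PhNTf2, Cs2CO3, DMF, rt
Reagents that add atoms: N-phenylbis(trifluoromethanesulfonimide), O=S(=O)(N(c1ccccc1)S(=O)(=O)C(F)(F)F)C(F)(F)F
Why: Triflation of the only free phenol with a mild triflyl donor that generates no strong acid, so the electron-rich styrene and the MOM acetals are left alone.

Step 13
Reactants: 17 3-bromo-4-chlorophenol
Product: 18 2-bromo-1-chloro-4-(methoxymethoxy)benzene
Conditions: MOMCl, K2CO3, DMF, 0 °C to rt
Reagents that add atoms: chloromethyl methyl ether, COCCl
Why: O-alkylation to the MOM ether, which is both the final protecting group of the ring E phenol and the directing group for the next step.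

Step 14
Reactants: 18 2-bromo-1-chloro-4-(methoxymethoxy)benzene
Product: 20 2-bromo-1-chloro-3-iodo-4-(methoxymethoxy)benzene, via ortho-lithiated arene 19 (not isolated)
Conditions: LiN(iPr)2 (1.1 equiv), THF, −78 °C; then iodine, −78 °C to rt
Reagents that add atoms: iodine, [I][I]
Why: Directed ortho-metalation: the proton between the OMOM group and bromine is the most acidic and is removed by the lithium amide at −78 °C, where the ortho-bromoaryllithium does not collapse to an aryne, and iodine quench gives the contiguous O, iodine, Br, Cl pattern of ring E.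

Step 15
Reactants: 16 2-chloro-4-[5-ethenyl-2-(methoxymethoxy)phenyl]-7-methoxy-3-(methoxymethoxy)phenanthren-6-yl trifluoromethanesulfonate, 20 2-bromo-1-chloro-3-iodo-4-(methoxymethoxy)benzene
Product: 22 6-[2-bromo-3-chloro-6-(methoxymethoxy)phenyl]-2-chloro-4-[5-ethenyl-2-(methoxymethoxy)phenyl]-7-methoxy-3-(methoxymethoxy)phenanthrene, via phenanthrenyl pinacol boronate 21 (not isolated)
Conditions: B2pin2, PdCl2(dppf) (5 mol%), KOAc, 1,4-dioxane, 90 °C; then 20 (1.3 equiv), K3PO4 (aq), 85 °C
Reagents that add atoms: none
Why: Miyaura borylation of the aryl triflate followed by Suzuki–Miyaura coupling; the carbon–iodine bond of 20 undergoes oxidative addition far faster than its C–Br and C–Cl bonds, so the bromide needed for the ring closure is kept.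

Step 16
Reactants: 22 6-[2-bromo-3-chloro-6-(methoxymethoxy)phenyl]-2-chloro-4-[5-ethenyl-2-(methoxymethoxy)phenyl]-7-methoxy-3-(methoxymethoxy)phenanthrene
Product: 24 tris(methoxymethyl) ether of the target macrocycle, via B-alkyl-9-BBN adduct 23 (not isolated)
Conditions: 9-BBN dimer, THF, 0 to 40 °C; then syringe-pump addition to PdCl2(dppf) (20 mol%), AsPh3, Cs2CO3, DMF/THF/H2O, 60 °C (final concentration about 1 mmol/L)
Reagents that add atoms: none
Why: 9-BBN adds to the ring D styrene with boron on the terminal carbon (anti-Markovnikov hydroboration); zerovalent palladium then inserts into the only C–Br bond, at the ring E carbon between C–Cl and the biaryl carbon, base-activated B-alkyl transmetalation delivers the primary alkyl group within the same molecule, and reductive elimination from divalent palladium forms the aryl–CH2 bond. The closest known reaction type is the intramolecular B-alkyl Suzuki–Miyaura macrocyclization used for cyclophanes and other macrocycles under pseudo-high dilution. One ring is closed, the 12-membered carbocycle, by C(sp2)–C(sp3) reductive elimination from a 13-membered palladacycle, the ring D arm and the ring E carbon being held close by the parallel C4 and C6 bonds of the phenanthrene. No stereocentre is formed; the two biaryl axes and the bay twist become locked, and because only the rotamer with the ring D arm and the ring E C–Br bond on the same face can cyclize, while rotation about the C6–ring E axis should be possible at 60 °C, a single relative configuration (racemic) is expected. The step needs chemoselectivity for C–Br over the two C–Cl bonds (secured by the dppf catalyst, which does not readily activate aryl chlorides at this temperature), terminal regioselectivity in the hydroboration (secured by 9-BBN on a styrene) and ring closure ahead of oligomerization (secured by slow addition and the U-shaped precursor).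

Step 17
Reactants: 24 tris(methoxymethyl) ether of the target macrocycle
Product: 25 target CNP0310669.0
Conditions: HCl (3 mol/L), MeOH/THF, 50 °C
Reagents that add atoms: none
Why: Acid-catalysed transacetalization cleaves the three MOM acetals, while the aryl methyl ether and both aryl chlorides are inert to dilute acid.

**Compound list**

1 | 2-bromo-4-hydroxybenzaldehyde | O=Cc1ccc(O)cc1Br | starting material
2 | 2-bromo-5-chloro-4-hydroxybenzaldehyde | O=Cc1cc(Cl)c(O)cc1Br | intermediate
3 | 2-bromo-4-hydroxy-5-methoxybenzaldehyde (6-bromovanillin) | COc1cc(C=O)c(Br)cc1O | starting material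
4 | 5-bromo-4-formyl-2-methoxyphenyl 4-methylbenzenesulfonate | COc1cc(C=O)c(Br)cc1OS(=O)(=O)c1ccc(C)cc1 | intermediate
5 | 4-formyl-2-methoxy-5-(4,4,5,5-tetramethyl-1,3,2-dioxaborolan-2-yl)phenyl 4-methylbenzenesulfonate | COc1cc(C=O)c(B2OC(C)(C)C(C)(C)O2)cc1OS(=O)(=O)c1ccc(C)cc1 | intermediate
6 | 4'-chloro-2,2'-diformyl-5'-hydroxy-4-methoxybiphenyl-5-yl 4-methylbenzenesulfonate | COc1cc(C=O)c(-c2cc(O)c(Cl)cc2C=O)cc1OS(=O)(=O)c1ccc(C)cc1 | intermediate
7 | 2-chloro-3-hydroxy-7-methoxyphenanthren-6-yl 4-methylbenzenesulfonate | COc1cc2ccc3cc(Cl)c(O)cc3c2cc1OS(=O)(=O)c1ccc(C)cc1 | intermediate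
8 | 4-bromo-2-chloro-3-hydroxy-7-methoxyphenanthren-6-yl 4-methylbenzenesulfonate | COc1cc2ccc3cc(Cl)c(O)c(Br)c3c2cc1OS(=O)(=O)c1ccc(C)cc1 | intermediate
9 | 4-bromo-2-chloro-7-methoxy-3-(methoxymethoxy)phenanthren-6-yl 4-methylbenzenesulfonate | COc1cc2ccc3cc(Cl)c(OCOC)c(Br)c3c2cc1OS(=O)(=O)c1ccc(C)cc1 | intermediate
10 | 3-bromo-4-hydroxybenzaldehyde | O=Cc1ccc(O)c(Br)c1 | starting material
11 | 3-bromo-4-(methoxymethoxy)benzaldehyde | COCOc1ccc(C=O)cc1Br | intermediate
12 | 2-bromo-4-ethenyl-1-(methoxymethoxy)benzene | C=Cc1ccc(OCOC)c(Br)c1 | intermediate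
13 | 2-[5-ethenyl-2-(methoxymethoxy)phenyl]-4,4,5,5-tetramethyl-1,3,2-dioxaborolane | C=Cc1ccc(OCOC)c(B2OC(C)(C)C(C)(C)O2)c1 | intermediate
14 | 2-chloro-4-[5-ethenyl-2-(methoxymethoxy)phenyl]-7-methoxy-3-(methoxymethoxy)phenanthren-6-yl 4-methylbenzenesulfonate | COc1cc2ccc3cc(Cl)c(OCOC)c(-c4cc(C=C)ccc4OCOC)c3c2cc1OS(=O)(=O)c1ccc(C)cc1 | intermediate
15 | 2-chloro-4-[5-ethenyl-2-(methoxymethoxy)phenyl]-7-methoxy-3-(methoxymethoxy)phenanthren-6-ol | COc1cc2ccc3cc(Cl)c(OCOC)c(-c4cc(C=C)ccc4OCOC)c3c2cc1O | intermediate
16 | 2-chloro-4-[5-ethenyl-2-(methoxymethoxy)phenyl]-7-methoxy-3-(methoxymethoxy)phenanthren-6-yl trifluoromethanesulfonate | COc1cc2ccc3cc(Cl)c(OCOC)c(-c4cc(C=C)ccc4OCOC)c3c2cc1OS(=O)(=O)C(F)(F)F | intermediate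
17 | 3-bromo-4-chlorophenol | Oc1ccc(Cl)c(Br)c1 | starting material
18 | 2-bromo-1-chloro-4-(methoxymethoxy)benzene | COCOc1ccc(Cl)c(Br)c1 | intermediate
19 | [2-bromo-3-chloro-6-(methoxymethoxy)phenyl]lithium | COCOc1ccc(Cl)c(Br)c1[Li] | intermediate
20 | 2-bromo-1-chloro-3-iodo-4-(methoxymethoxy)benzene | COCOc1ccc(Cl)c(Br)c1I | intermediate
21 | 2-{2-chloro-4-[5-ethenyl-2-(methoxymethoxy)phenyl]-7-methoxy-3-(methoxymethoxy)phenanthren-6-yl}-4,4,5,5-tetramethyl-1,3,2-dioxaborolane | COc1cc2ccc3cc(Cl)c(OCOC)c(-c4cc(C=C)ccc4OCOC)c3c2cc1B1OC(C)(C)C(C)(C)O1 | intermediate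
22 | 6-[2-bromo-3-chloro-6-(methoxymethoxy)phenyl]-2-chloro-4-[5-ethenyl-2-(methoxymethoxy)phenyl]-7-methoxy-3-(methoxymethoxy)phenanthrene | COc1cc2ccc3cc(Cl)c(OCOC)c(-c4cc(C=C)ccc4OCOC)c3c2cc1-c1c(OCOC)ccc(Cl)c1Br | intermediate
23 | 9-(2-{3-[6-(2-bromo-3-chloro-6-(methoxymethoxy)phenyl)-2-chloro-7-methoxy-3-(methoxymethoxy)phenanthren-4-yl]-4-(methoxymethoxy)phenyl}ethyl)-9-borabicyclo[3.3.1]nonane | COc1cc2ccc3cc(Cl)c(OCOC)c(-c4cc(CCB5C6CCCC5CCC6)ccc4OCOC)c3c2cc1-c1c(OCOC)ccc(Cl)c1Br | intermediate
24 | tris(methoxymethyl) ether of the target macrocycle (the three phenols of 25 as OCH2OCH3) | COc1cc2ccc3cc(Cl)c(OCOC)c4c3c2cc1-c1c(OCOC)ccc(Cl)c1CCc1ccc(OCOC)c-4c1 | intermediate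
25 | target CNP0310669.0: 2-chloro-7-methoxyphenanthren-3-ol whose C4 is bonded to C1 of ring D (2-hydroxy-1,5-phenylene) and whose C6 is bonded to C2 of ring E (6-chloro-3-hydroxy-1,2-phenylene), ring D C5 and ring E C1 being joined by CH2CH2; racemic | COc1cc2ccc3cc(Cl)c(O)c4c3c2cc1-c1c(O)ccc(Cl)c1CCc1ccc(O)c-4c1 | target

**Step count and risks**

Total steps: 17. Longest linear sequence: 11 (3 to 4, 6, 7, 8, 9, 14, 15, 16, 22, 24, 25).

Steps most likely to fail:

1. Step 16. Intermolecular coupling to oligomers, protodeboronation or beta-hydride elimination of the alkylpalladium species may outrun ring closure, and oxidative addition at the doubly ortho-substituted C–Br bond may be slow. Fallback: setting out from 22, an intramolecular Mizoroki–Heck reaction (Pd(OAc)2, P(o-tol)3, NaOAc, DMF, 110 °C, high dilution) would form the same aryl–carbon bond and give the macrocyclic (Z)-stilbene tris(methoxymethyl) ether F1. Diimide reduction of the new CH=CH bridge (TsNHNH2, NaOAc, THF/H2O, reflux) would then return to the route at 24.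

2. Step 10. Transmetalation and reductive elimination at the bay carbon may be so slow that protodeboronation of 13 and insertion into the C2–Cl bond take over. Fallback: ring D is attached before the phenanthrene is closed, setting out from 2.
   - Iodination at the remaining ortho carbon (N-iodosuccinimide, MeCN) would give 2-bromo-5-chloro-4-hydroxy-3-iodobenzaldehyde F2.
   - MOM protection (NaH, MOMCl) would give 2-bromo-5-chloro-3-iodo-4-(methoxymethoxy)benzaldehyde F3.
   - Suzuki–Miyaura coupling with 13 at the carbon–iodine bond would give the biaryl bromoaldehyde F4.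
   - A second Suzuki–Miyaura coupling at its C–Br bond with boronate 5 (made from 4 as in step 3) would give the teraryl dialdehyde F5.
   - A McMurry coupling (low-valent titanium from TiCl4 and Zn, THF, reflux, chosen because hot acetic acid would endanger the MOM acetals) would close ring B and return to the route at 14.

3. Step 15. Slow transmetalation in forming the tri-ortho-substituted biaryl may allow protodeboronation of 21 or a second coupling at the C–Br bond of the product. Fallback: the roles of the partners are exchanged, setting out from 18 and 16. Lithiation of 18 as in step 14 to 19 and transmetalation with ZnCl2 would give [2-bromo-3-chloro-6-(methoxymethoxy)phenyl]zinc chloride F6. Negishi coupling with triflate 16 (Pd(PPh3)4, THF, 60 °C) would then return to the route at 22.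

Further compounds
F1 | step 16 | macrocyclic (Z)-stilbene tris(methoxymethyl) ether (24 with a cis CH=CH bridge in place of CH2CH2) | COc1cc2ccc3cc(Cl)c(OCOC)c4c3c2cc1-c1c(OCOC)ccc(Cl)c1/C=C\c1ccc(OCOC)c-4c1
F2 | step 10 | 2-bromo-5-chloro-4-hydroxy-3-iodobenzaldehyde | O=Cc1cc(Cl)c(O)c(I)c1Br
F3 | step 10 | 2-bromo-5-chloro-3-iodo-4-(methoxymethoxy)benzaldehyde | O=Cc1cc(Cl)c(OCOC)c(I)c1Br
F4 | step 10 | biaryl bromoaldehyde: 2-bromo-5-chloro-3-[5-ethenyl-2-(methoxymethoxy)phenyl]-4-(methoxymethoxy)benzaldehyde | O=Cc1cc(Cl)c(OCOC)c(-c2cc(C=C)ccc2OCOC)c1Br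
F5 | step 10 | teraryl dialdehyde: 5-{3-chloro-5-[5-ethenyl-2-(methoxymethoxy)phenyl]-6-formyl... ring C unit}-4-formyl-2-methoxyphenyl 4-methylbenzenesulfonate (ring A and ring C each with CHO ortho to the biaryl bond, ring D on the ring C carbon between the biaryl bond and OMOM) | COc1cc(C=O)c(-c2c(C=O)cc(Cl)c(OCOC)c2-c2cc(C=C)ccc2OCOC)cc1OS(=O)(=O)c1ccc(C)cc1
F6 | step 15 | [2-bromo-3-chloro-6-(methoxymethoxy)phenyl]zinc chloride | COCOc1ccc(Cl)c(Br)c1[Zn]Cl
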